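## Structural features

Compound 21 is a 3,7-dioxabicyclo[3.3.0]octan-2-one. A γ-butyrolactone (ring A: C1, C2, O3, C4, C5) and a tetrahydrofuran (ring B: C1, C5, C6, O7, C8) share the C1–C5 bond and are cis-fused. The stereocentres C8, C1, C5 and C4 form an unbroken chain. The bridgehead hydrogens are cis and both aryl groups lie on the convex face: 4-hydroxy-3-methoxyphenyl at C8 and 4-hydroxy-3,5-dimethoxyphenyl at C4, which corresponds to (1S,4S,5R,8S). The fragile elements are the two free phenols on electron-rich rings and the benzylic C4–O3 (acyloxy) and C8–O7 (ether) bonds para to a phenolic oxygen. These bonds ionise under acid, are open to hydrogenolysis and can be expelled through a quinone methide under base; C1 is in addition α to the carbonyl group and β to O7. The real difficulty is that the bicycle is almost symmetric yet carries two different arenes and only one carbonyl group. A dimerisation of one phenylpropanoid unit is therefore excluded, and the place of each arene relative to C2 has to follow from the connectivity of the precursors while four contiguous centres are set in the absolute sense. The key step uses the following feature: if O3 is taken out of ring A and C2 is joined directly to C4, ring A contracts to a 2-arylcyclobutanone fused to ring B. That 3-oxabicyclo[3.2.0]heptane is the [2+2] adduct of a C1=C2 alkene and a C5=C4 styrene held together by the C8–O7–C6 tether, with boron on C2 as the placeholder for the carbonyl oxygen.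

## Logic of the disconnections

**21 ⇒ 20.** The two phenolic O–H bonds are traced back to O–Si bonds. Free phenols on these rings would not survive the hydride base, the peracid and the photochemical step. A silyl group, unlike a benzyl group, leaves without hydrogenolysis, which would endanger the C4–O3 and C8–O7 bonds. The skeleton is not simplified; the gain is a robust, non-acidic substrate for every earlier step. The forward step needs a buffered fluoride source so that no phenoxide expels the C4 carboxylate or the C8 alkoxide.

**20 ⇒ 19.** The O3–C4 bond is cut and C4 is reattached to C2 (reverse of an oxygen insertion). This replaces a C–O bond between two stereocentres by a C–C bond that a cycloaddition can make, and it turns the lactone into a strained ketone that accepts oxygen readily. The forward step must insert oxygen on the C4 side of C2 and not on the C1 side, with retention at C4.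

**19 ⇒ 18 ⇒ 16.** The C2 carbonyl group is traced back through the C2–OH bond of 18 to the C2–B bond of 16. A ketene-type carbon cannot be carried through a sensitised cycloaddition, whereas an alkenyl boronate can, and the boron also stabilises the radical at C2. The gain is that C2 enters as an ordinary alkene carbon. The demand is an oxidation of C–B that leaves the aryl silyl ethers alone; the configuration at C2 is of no consequence.

**16 ⇒ 15.** C1–C5 and C2–C4 are cut (retro-[2+2]). This opens ring B and the cyclobutane together, removes four stereocentres and leaves an acyclic diene ether with the single centre C8. The forward step must excite the styrene only, form the fused and not the crossed adduct, and let C8 decide the face of the C1=C2 alkene that is attacked.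

**15 ⇒ 13 + 14.** The C2–B bond (and the C1–H bond) is cut, which returns the alkenyl boronate to a terminal alkyne. The alkyne survives the basic etherification, whereas a boronate next to an alkoxide would not. The forward hydroboration must be syn, terminal-selective and must spare the styrene.

**13 ⇒ 6 + 11.** O7–C6 is cut. This divides the molecule into a guaiacyl half that carries the only stereocentre and an achiral syringyl half. The bond is formed at the primary carbon, so C8–O is never broken. The forward step needs a base that does not isomerise the propargylic system and an allylic electrophile that reacts before it ionises.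

**11 ⇒ 9 ⇒ 7.** The C6–Br bond is traced to C6–OH and the aryl O–Si bond to the phenol. The gain is a commercial starting material that already has the E alkene and all three carbons. The demand is silylation of the phenol in the presence of the primary alcohol and a non-acidic activation of the allylic position.

**6 ⇒ 5 ⇒ 2 + 3.** After exchange of the alkyne C–H for C–Si, the C8–C1 bond is cut between an aldehyde carbon and an alkynyl carbon. This creates C8 by a catalytic asymmetric addition and reduces the guaiacyl half to an aromatic aldehyde. The forward step must select one face of an electron-rich aryl aldehyde.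

**2 ⇒ 1.** The aryl O–Si bond is cut; the forward step is a plain phenol silylation.

## Other disconnections considered

**Alternative 1:** The cut removes O7–C8, C1–C5 and O3–C2 and leads back to an epoxy alcohol (A1) and a benzylidene malonate (A2). In the forward sense the alkoxide of A1 adds to A2 in a conjugate fashion, the malonate carbanion opens the oxirane at C5 in a 5-exo-tet closure with inversion, and the liberated C4 alkoxide lactonises onto the ester on the same face to give A3.
- In its favour: three bonds, both rings and the C1 quaternary centre arise in one flask from two simple fragments, and the absolute configuration comes from a catalytic asymmetric epoxidation.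
- Against it, the stereochemical bookkeeping: inversion at C5 with retention at C4 turns a trans-oxirane into the lactone whose C4 aryl group is cis to C6 (concave face). The exo aryl group of A3 therefore requires the cis-oxirane A1. The E alkene of 7 cannot be used directly, and asymmetric epoxidation of a Z allylic alcohol is slower and less selective.
- Further points against: the conjugate addition is reversible, so C8 is not firmly controlled. Epoxide migration and 6-endo opening at benzylic C4 can compete. The extra ester at C1 must be removed under halide and heat, next to a benzylic lactone C–O bond. The benzyl ethers must be removed by hydrogenolysis in the presence of two benzylic C–O bonds.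
- Comparison: on structure it builds the lactone at the right oxidation level but carries an extra carbon; the chosen plan carries none and derives C4 from an alkene whose geometry does not matter. On mechanism it is closed-shell, polar chemistry without photochemical equipment, which makes it the equal or better of the chosen plan for scale-up. On step economy its longest linear sequence should be shorter, a point in its favour, while the total number of operations is comparable.

**Alternative 2:** The cut removes C1–C8 and O7–C6, a retro-(3+2) that leads to the cyclopropane-fused lactone A4 and the silylated aldehyde A5. In the forward sense MgI2 delivers iodide to C6 and opens the three-membered ring. The nucleophilic C1 so unmasked adds to A5, and the resulting alkoxide displaces iodide in a 5-exo-tet closure to give A6.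
- In its favour: the union is convergent and uses the guaiacyl half at the aldehyde level, one step from 1, with no asymmetric step of its own. This is better than the chosen plan on that point, since the configuration is relayed from C4 and C5 of A4. The lactone enforces cis fusion, and the C4 aryl group is already placed.
- Against it: C6 carries no donor, so ring opening depends on nucleophilic iodide and heat. The Lewis acid can ionise the electron-rich benzylic C4–O3 bond of A4. The configuration at C8 depends on an aldol step that can revert before the ring closes. A4 needs an enantioenriched precursor and an intramolecular cyclopropanation. The C1 ester has to be removed afterwards.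
- Comparison: on structure both plans use strain (a cyclopropane here, a cyclobutanone there) and both rely on a ring to fix the fusion; they are equal on that point. On mechanism the ionic cascade has no counterpart to the facial-selectivity question of the cycloaddition but has its own open question at C8. On step economy the two are expected to be about equal.

**Alternative 3:** The cut removes C6–C5 and C8–C1, a retro-1,3-dipolar cycloaddition that leads to the butenolide A7 and the carbonyl ylide A9, which is released from the α-chlorobenzyl silylmethyl ether A8. In the forward sense CsF removes the silyl group of A8 while chloride leaves. The ylide A9 adds across the electron-poor alkene of A7 on the face away from the C4 aryl group. Its nucleophilic CH2 terminus bonds to C5 and its benzylic terminus to C1, which gives A10.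
- In its favour: A10 has the complete skeleton at the right oxidation level with no surplus carbon and is one deprotection from 21. This is the shortest plan and better than the chosen one on step economy. The controlling centre C4 sits directly on the reacting ring, which should give strong facial control.
- Against it: A7 has an acidic hydrogen at C4 (benzylic and vinylogously α to the carbonyl group), so fluoride can racemise it through the hydroxyfuran tautomer. A8 is an α-chloro ether of an electron-rich arene and ionises very easily. The orientation of the aryl group at C8 (exo or endo) is not fixed by the mechanism. The final hydrogenolysis again meets two benzylic C–O bonds.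
- Comparison: on structure it is the most direct. On mechanism a near-concerted cycloaddition transfers alkene geometry cleanly, which the stepwise biradical route does not need but also cannot claim. The chosen plan is longer but sets its single controlling centre by asymmetric catalysis at a position that cannot racemise and removes its protecting groups without hydrogen.

Key step: step 8

## Remarks before the steps

- **Numbering and abbreviations.** The core atoms keep the numbering of 21 (C1, C2, O3, C4, C5, C6, O7, C8) in all intermediates. ArG = 3-methoxy-4-[(triisopropylsilyl)oxy]phenyl; ArS = 3,5-dimethoxy-4-[(triisopropylsilyl)oxy]phenyl; Bpin = 4,4,5,5-tetramethyl-1,3,2-dioxaborolan-2-yl.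
- **Correction of a structure name.** The cycloadduct that follows from the bonds C1–C5 and C2–C4 has the guaiacyl carbon at position 4, boron at 6 and the syringyl carbon at 7 of the 3-oxabicyclo[3.2.0]heptane (or 2, 7 and 6 when numbered from the other bridgehead). A 2-guaiacyl-7-syringyl-6-boryl locant set would put both aryl-bearing carbons on the same bridgehead, a constitution that the tether cannot deliver and that could not lead to 21. Compound 16 has the former constitution.
- **Design change.** Both phenols carry triisopropylsilyl instead of a smaller silyl group, because aryl triisopropylsilyl ethers tolerate carbonate in methanol, a sodium alkoxide and perborate. The sensitiser is a neutral homoleptic iridium complex, to keep electron transfer from the electron-rich arenes out of the picture.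
- **Assumption.** The (S,S) antipode of ProPhenol is written for step 2 on the premise that alkynyl transfer follows the facial preference of other aldehyde alkynylations with this ligand family. If a first run shows the opposite sense, the (R,R) ligand is used and nothing else changes.

## Route

Step 1
Reactants: 1 vanillin (4-hydroxy-3-methoxybenzaldehyde)
Product: 2 3-methoxy-4-[(triisopropylsilyl)oxy]benzaldehyde (ArG–CHO)
Conditions: TIPSCl (1.1 equiv), imidazole (2 equiv), DMF, rt
Reagents that add atoms: chlorotriisopropylsilane, CC(C)[Si](Cl)(C(C)C)C(C)C
Why: Imidazole-promoted O-silylation of the phenol; the aldehyde is untouched. The triisopropylsilyl ether is chosen because it withstands the carbonate, alkoxide and perborate media of steps 3, 6 and 9 better than a smaller silyl ether.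

Step 2
Reactants: 2 3-methoxy-4-[(triisopropylsilyl)oxy]benzaldehyde; 3 trimethylsilylacetylene
Product: 5 (1R)-1-ArG-3-(trimethylsilyl)prop-2-yn-1-ol, via methyl(trimethylsilylethynyl)zinc 4 (not isolated)
Conditions: 3 (3 equiv), Me2Zn (3 equiv), (S,S)-ProPhenol (10 mol%), Ph3P=O (20 mol%), toluene, rt; then 2, 4 °C; aq. NH4Cl
Reagents that add atoms: none
Why: Catalytic asymmetric alkynylation of an aryl aldehyde by a dinuclear zinc–ProPhenol complex: the alkynylzinc 4, formed by deprotonation of 3, is delivered to the Si face of the aldehyde held on the neighbouring zinc centre, which sets C8. The descriptor is R only because the silylalkynyl group outranks the aryl group.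

Step 3
Reactants: 5 (1R)-1-ArG-3-(trimethylsilyl)prop-2-yn-1-ol
Product: 6 (1S)-1-ArG-prop-2-yn-1-ol
Conditions: K2CO3 (0.3 equiv), MeOH, 0 °C → rt
Reagents that add atoms: none
Why: Methanolysis of the C(sp)–Si bond by catalytic methoxide; the aryl triisopropylsilyl ether and the carbinol centre are inert under these conditions. The descriptor changes from R to S because ethynyl ranks below aryl, not because the centre is touched.

Step 4
Reactants: 7 sinapyl alcohol ((2E)-3-(4-hydroxy-3,5-dimethoxyphenyl)prop-2-en-1-ol)
Product: 9 (2E)-3-ArS-prop-2-en-1-ol, via sodium sinapyl phenoxide 8 (not isolated)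
Conditions: NaH (1.0 equiv), THF, 0 °C; then TIPSCl (1.05 equiv), 0 °C → rt
Reagents that add atoms: chlorotriisopropylsilane, CC(C)[Si](Cl)(C(C)C)C(C)C
Why: Chemoselective O-silylation of a phenoxide: one equivalent of base deprotonates only the phenol (roughly six pKa units more acidic than the allylic alcohol). The hindered silyl chloride reacts with the phenoxide but not with the neutral primary alcohol in the absence of a nucleophilic catalyst.

Step 5
Reactants: 9 (2E)-3-ArS-prop-2-en-1-ol
Product: 11 (1E)-1-ArS-3-bromoprop-1-ene, via allylic mesylate 10 (not isolated)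
Conditions: MsCl (1.2 equiv), Et3N (1.5 equiv), THF, −40 °C; then LiBr (4 equiv), −40 → 0 °C
Reagents that add atoms: lithium bromide, [Li+].[Br-]
Why: Mesylation followed by Finkelstein-type SN2 displacement by bromide at the primary carbon, run without acid so that the electron-rich cinnamyl system does not ionise; the E alkene is retained. The mesyl group serves only as the transient leaving group, and the bromide is used at once without chromatography.

Step 6
Reactants: 6 (1S)-1-ArG-prop-2-yn-1-ol; 11 (1E)-1-ArS-3-bromoprop-1-ene
Product: 13 (1S)-1-ArG-prop-2-yn-1-yl (2E)-3-ArS-prop-2-en-1-yl ether, via sodium propargylic alkoxide 12 (not isolated)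
Conditions: NaH (1.1 equiv), THF, 0 °C; then 11 (1.2 equiv), Bu4NI (10 mol%), 0 °C → rt
Reagents that add atoms: none
Why: Williamson ether synthesis: the secondary alkoxide 12 displaces bromide at the primary allylic carbon (SN2, linear E ether) and forms O7–C6. The C8–O bond is never broken, so the S configuration is carried over; THF is used because NaH in DMF would cleave aryl silyl ethers.

Step 7
Reactants: 13 (1S)-1-ArG-prop-2-yn-1-yl (2E)-3-ArS-prop-2-en-1-yl ether; 14 pinacolborane
Product: 15 (1S,2E)-1-ArG-3-Bpin-prop-2-en-1-yl (2E)-3-ArS-prop-2-en-1-yl ether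
Conditions: 14 (1.5 equiv), Cp2Zr(H)Cl (10 mol%), Et3N (10 mol%), CH2Cl2, rt → 40 °C
Reagents that add atoms: none
Why: Zirconocene hydride-catalysed hydroboration of the terminal alkyne: syn hydrozirconation places zirconium on the terminal carbon, and exchange with 14 gives the E alkenyl boronate and returns the hydride. The 1,2-disubstituted styrene is hydrometallated far more slowly, and a copper boryl catalyst is avoided because it would eliminate the propargylic ether to an allene.

Step 8
Reactants: 15 (1S,2E)-1-ArG-3-Bpin-prop-2-en-1-yl (2E)-3-ArS-prop-2-en-1-yl ether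
Product: 16 2-[(1R,4S,5S,6R,7S)-4-ArG-7-ArS-3-oxabicyclo[3.2.0]heptan-6-yl]-4,4,5,5-tetramethyl-1,3,2-dioxaborolane (cis ring fusion; ArG, ArS and boron on the convex face)
Conditions: fac-Ir(dFppy)3 (1 mol%), MeCN (0.02 M), freeze–pump–thaw degassed, blue LEDs (427 nm), rt
Reagents that add atoms: none
Why: The excited sensitiser passes triplet energy to the sinapyl styrene of 15 only, since the alkenyl boronate and the unconjugated guaiacyl ring lie much higher in triplet energy; the closest known reaction type is the visible-light sensitised intramolecular [2+2] cycloaddition of styrenes with tethered alkenes, alkenyl boronates included. The β-carbon C5 of the twisted styrene triplet adds to C1 in a 5-exo-trig radical closure that forms ring B (C1–C5) and leaves a triplet 1,4-biradical stabilised at benzylic C4 and at α-boryl C2; after intersystem crossing, radical recombination between C2 and C4 closes the cyclobutane. C1 and C5 can only be cis because a trans-fused bicyclo[3.2.0]heptane is too strained, and their absolute sense is set by C8: in the chair-like transition state of the 5-exo closure the C8–H bond eclipses the C1=C2 alkene and the aryl group points away from the forming ring, which puts the aryl group trans to C2 and on the convex face. C4 is set in the recombination, where the planar benzylic radical turns its aryl group away from C6 (exo); the E or Z geometry of the styrene is lost in the triplet and does not matter. C2 should carry boron on the convex face trans to C8, but this centre becomes a carbonyl carbon in step 10, so either epimer serves. The step needs chemoselective sensitisation (the neutral homoleptic complex has a triplet energy of about 60 kcal/mol, enough for a β-alkylstyrene, and is only a weak excited-state oxidant, so electron transfer from the electron-rich arenes is not expected to compete), fused and not crossed regiochemistry (secured by the three-atom tether and the preference for a five-membered ring in the first bond), and facial selectivity (secured by C8). Oxygen is excluded because it quenches both the sensitiser and the biradical.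

Step 9
Reactants: 16 2-[(1R,4S,5S,6R,7S)-4-ArG-7-ArS-3-oxabicyclo[3.2.0]heptan-6-yl]-4,4,5,5-tetramethyl-1,3,2-dioxaborolane
Product: 18 (1R,4S,5R,6R,7S)-4-ArG-7-ArS-3-oxabicyclo[3.2.0]heptan-6-ol, via cyclobutyl pinacol borate 17 (not isolated)
Conditions: NaBO3·4H2O (5 equiv), THF/H2O (1:1), rt
Reagents that add atoms: sodium perborate, [Na+].[O-]B1OO1
Why: Perborate oxidation of the secondary alkyl boronate: peroxide adds to boron, C2 migrates to oxygen with retention, and the borate 17 is hydrolysed in the aqueous medium. Perborate is mild enough for the aryl silyl ethers and the benzylic ether at C8.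

Step 10
Reactants: 18 (1R,4S,5R,6R,7S)-4-ArG-7-ArS-3-oxabicyclo[3.2.0]heptan-6-ol
Product: 19 (1R,4S,5S,7S)-4-ArG-7-ArS-3-oxabicyclo[3.2.0]heptan-6-one
Conditions: Dess–Martin periodinane (1.3 equiv), NaHCO3 (5 equiv), CH2Cl2, 0 °C → rt
Reagents that add atoms: none
Why: Dess–Martin oxidation of the secondary cyclobutanol under bicarbonate buffering; the C2 centre disappears, so its configuration in 16 is of no consequence. C4, now α to the ketone, already has the thermodynamically preferred exo aryl group, and C1 cannot epimerise because a trans-fused bicyclo[3.2.0]heptanone is prohibitively strained.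

Step 11
Reactants: 19 (1R,4S,5S,7S)-4-ArG-7-ArS-3-oxabicyclo[3.2.0]heptan-6-one
Product: 20 (1S,4S,5R,8S)-8-ArG-4-ArS-3,7-dioxabicyclo[3.3.0]octan-2-one
Conditions: mCPBA (1.3 equiv), NaHCO3 (3 equiv), CH2Cl2, 0 °C
Reagents that add atoms: 3-chloroperbenzoic acid, OOC(=O)c1cccc(Cl)c1
Why: Baeyer–Villiger oxidation driven by relief of cyclobutanone strain: the peracid adds to C2 and the electron-rich secondary benzylic C4 migrates to oxygen in preference to C1, which is deactivated by the adjacent C8–O7 bond. Migration proceeds with retention, so O3 enters between C2 and C4 and the exo aryl configuration is kept.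

Step 12
Reactants: 20 (1S,4S,5R,8S)-8-ArG-4-ArS-3,7-dioxabicyclo[3.3.0]octan-2-one
Product: 21 (1S,4S,5R,8S)-8-(4-hydroxy-3-methoxyphenyl)-4-(4-hydroxy-3,5-dimethoxyphenyl)-3,7-dioxabicyclo[3.3.0]octan-2-one
Conditions: TBAF (3 equiv), AcOH (3 equiv), THF, 0 °C → rt
Reagents that add atoms: none
Why: Fluoride cleaves both aryl O–Si bonds, and the acetic acid buffer protonates each phenoxide at once. This suppresses quinone methide formation at C4 and C8 and base-induced elimination across C1–C8, so no stereocentre is touched.

## Compound list

1 | vanillin (4-hydroxy-3-methoxybenzaldehyde) | COc1cc(C=O)ccc1O | starting material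
2 | 3-methoxy-4-[(triisopropylsilyl)oxy]benzaldehyde | COc1cc(C=O)ccc1O[Si](C(C)C)(C(C)C)C(C)C | intermediate
3 | trimethylsilylacetylene | C#C[Si](C)(C)C | starting material
4 | methyl[(trimethylsilyl)ethynyl]zinc | C[Zn]C#C[Si](C)(C)C | intermediate
5 | (1R)-1-{3-methoxy-4-[(triisopropylsilyl)oxy]phenyl}-3-(trimethylsilyl)prop-2-yn-1-ol | COc1cc([C@H](C#C[Si](C)(C)C)O)ccc1O[Si](C(C)C)(C(C)C)C(C)C | intermediate
6 | (1S)-1-{3-methoxy-4-[(triisopropylsilyl)oxy]phenyl}prop-2-yn-1-ol | COc1cc([C@H](C#C)O)ccc1O[Si](C(C)C)(C(C)C)C(C)C | intermediate
7 | sinapyl alcohol ((2E)-3-(4-hydroxy-3,5-dimethoxyphenyl)prop-2-en-1-ol) | COc1cc(/C=C/CO)cc(OC)c1O | starting material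
8 | sodium 4-[(1E)-3-hydroxyprop-1-en-1-yl]-2,6-dimethoxyphenolate | COc1cc(/C=C/CO)cc(OC)c1[O-].[Na+] | intermediate
9 | (2E)-3-{3,5-dimethoxy-4-[(triisopropylsilyl)oxy]phenyl}prop-2-en-1-ol | COc1cc(/C=C/CO)cc(OC)c1O[Si](C(C)C)(C(C)C)C(C)C | intermediate
10 | (2E)-3-{3,5-dimethoxy-4-[(triisopropylsilyl)oxy]phenyl}prop-2-en-1-yl methanesulfonate | COc1cc(/C=C/COS(C)(=O)=O)cc(OC)c1O[Si](C(C)C)(C(C)C)C(C)C | intermediate
11 | {4-[(1E)-3-bromoprop-1-en-1-yl]-2,6-dimethoxyphenoxy}triisopropylsilane | COc1cc(/C=C/CBr)cc(OC)c1O[Si](C(C)C)(C(C)C)C(C)C | intermediate
12 | sodium (1S)-1-{3-methoxy-4-[(triisopropylsilyl)oxy]phenyl}prop-2-yn-1-olate | COc1cc([C@H](C#C)[O-])ccc1O[Si](C(C)C)(C(C)C)C(C)C.[Na+] | intermediate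
13 | (1S)-1-{3-methoxy-4-[(triisopropylsilyl)oxy]phenyl}prop-2-yn-1-yl (2E)-3-{3,5-dimethoxy-4-[(triisopropylsilyl)oxy]phenyl}prop-2-en-1-yl ether | COc1cc([C@H](C#C)OC/C=C/c2cc(OC)c(O[Si](C(C)C)(C(C)C)C(C)C)c(OC)c2)ccc1O[Si](C(C)C)(C(C)C)C(C)C | intermediate
14 | pinacolborane (4,4,5,5-tetramethyl-1,3,2-dioxaborolane) | CC1(C)OBOC1(C)C | starting material
15 | 2-[(1E,3S)-3-{3-methoxy-4-[(triisopropylsilyl)oxy]phenyl}-3-({(2E)-3-{3,5-dimethoxy-4-[(triisopropylsilyl)oxy]phenyl}prop-2-en-1-yl}oxy)prop-1-en-1-yl]-4,4,5,5-tetramethyl-1,3,2-dioxaborolane | COc1cc([C@H](/C=C/B2OC(C)(C)C(C)(C)O2)OC/C=C/c2cc(OC)c(O[Si](C(C)C)(C(C)C)C(C)C)c(OC)c2)ccc1O[Si](C(C)C)(C(C)C)C(C)C | intermediate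
16 | 2-[(1R,4S,5S,6R,7S)-4-{3-methoxy-4-[(triisopropylsilyl)oxy]phenyl}-7-{3,5-dimethoxy-4-[(triisopropylsilyl)oxy]phenyl}-3-oxabicyclo[3.2.0]heptan-6-yl]-4,4,5,5-tetramethyl-1,3,2-dioxaborolane | COc1cc([C@H]2OC[C@H]3[C@@H]2[C@H](B2OC(C)(C)C(C)(C)O2)[C@@H]3c2cc(OC)c(O[Si](C(C)C)(C(C)C)C(C)C)c(OC)c2)ccc1O[Si](C(C)C)(C(C)C)C(C)C | intermediate
17 | 2-{[(1R,4S,5R,6R,7S)-4-{3-methoxy-4-[(triisopropylsilyl)oxy]phenyl}-7-{3,5-dimethoxy-4-[(triisopropylsilyl)oxy]phenyl}-3-oxabicyclo[3.2.0]heptan-6-yl]oxy}-4,4,5,5-tetramethyl-1,3,2-dioxaborolane | COc1cc([C@H]2OC[C@H]3[C@@H]2[C@H](OB2OC(C)(C)C(C)(C)O2)[C@@H]3c2cc(OC)c(O[Si](C(C)C)(C(C)C)C(C)C)c(OC)c2)ccc1O[Si](C(C)C)(C(C)C)C(C)C | intermediate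
18 | (1R,4S,5R,6R,7S)-4-{3-methoxy-4-[(triisopropylsilyl)oxy]phenyl}-7-{3,5-dimethoxy-4-[(triisopropylsilyl)oxy]phenyl}-3-oxabicyclo[3.2.0]heptan-6-ol | COc1cc([C@H]2OC[C@H]3[C@@H]2[C@H](O)[C@@H]3c2cc(OC)c(O[Si](C(C)C)(C(C)C)C(C)C)c(OC)c2)ccc1O[Si](C(C)C)(C(C)C)C(C)C | intermediate
19 | (1R,4S,5S,7S)-4-{3-methoxy-4-[(triisopropylsilyl)oxy]phenyl}-7-{3,5-dimethoxy-4-[(triisopropylsilyl)oxy]phenyl}-3-oxabicyclo[3.2.0]heptan-6-one | COc1cc([C@H]2OC[C@H]3[C@@H]2C(=O)[C@@H]3c2cc(OC)c(O[Si](C(C)C)(C(C)C)C(C)C)c(OC)c2)ccc1O[Si](C(C)C)(C(C)C)C(C)C | intermediate
20 | (1S,4S,5R,8S)-8-{3-methoxy-4-[(triisopropylsilyl)oxy]phenyl}-4-{3,5-dimethoxy-4-[(triisopropylsilyl)oxy]phenyl}-3,7-dioxabicyclo[3.3.0]octan-2-one | COc1cc([C@H]2OC[C@H]3[C@@H]2C(=O)O[C@@H]3c2cc(OC)c(O[Si](C(C)C)(C(C)C)C(C)C)c(OC)c2)ccc1O[Si](C(C)C)(C(C)C)C(C)C | intermediate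
21 | (1S,4S,5R,8S)-8-(4-hydroxy-3-methoxyphenyl)-4-(4-hydroxy-3,5-dimethoxyphenyl)-3,7-dioxabicyclo[3.3.0]octan-2-one | COc1cc([C@H]2OC[C@H]3[C@@H]2C(=O)O[C@@H]3c2cc(OC)c(O)c(OC)c2)ccc1O | target

## Step count and least certain steps

Total: 12 steps. Longest linear sequence: 10 steps (steps 1, 2, 3, 6, 7, 8, 9, 10, 11, 12, from 1 to 21).

**Step 8 (key step).** The most likely failure is insufficient facial discrimination in the first bond formation. With an E alkene the allylic strain that keeps the C8–H bond eclipsed with C1=C2 is small, so the conformer with the aryl group in that position can compete. It would give the cycloadduct whose new centres have the opposite absolute sense. The fallback changes the control element. It sets out from 13: rhodium-catalysed trans-hydroboration with 14 ([Rh(cod)Cl]2, P(iPr)3, Et3N, cyclohexane, rt), which runs through a rhodium vinylidene, gives the (Z)-alkenyl boronate F1. In F1 the boryl group is cis to C8 and raises the allylic 1,3-strain of the unwanted conformer sharply. Sensitised cycloaddition under the conditions of step 8 then passes through the same 1,4-biradical, provided ring closure outpaces reversion, and comes back to the route at 16.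

**Step 2.** Enantiofacial selection may be incomplete, or addition slow, because the aldehyde is electron-rich and the aryl and alkynyl groups are of similar size at the zinc centre. The fallback replaces asymmetric catalysis by resolution. It sets out from 2: ethynylmagnesium bromide (THF, 0 °C) gives the racemic alkynol F2. Lipase-catalysed acetylation (Candida antarctica lipase B, vinyl acetate, tert-butyl methyl ether) should, by the empirical size rule for lipases (aryl large, ethynyl medium), convert the R enantiomer into the acetate F3 and leave the S alcohol. This is 6, so the fallback comes back at 6 and makes step 3 unnecessary, at the price of half the material.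

**Step 6.** The electron-rich allylic bromide may ionise or eliminate before substitution, and the base may cause propargyl-to-allenyl isomerisation of the alkoxide or product, which would erode the configuration at C8. The fallback changes the mode of activation. It sets out from 9 and 5: acetylation of 9 (Ac2O, pyridine) gives the allylic acetate F4. Allylic etherification of 5 as its zinc alkoxide (Et2Zn, Pd(OAc)2, 2-(di-tert-butylphosphino)biphenyl, THF, rt) proceeds through a π-allyl complex of divalent palladium that is attacked at the unsubstituted terminus and gives the silylalkynyl ether F5. Treatment with K2CO3 in MeOH then frees the alkyne and comes back to the route at 13.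

**Step 11.** Migration of C1 may compete with that of C4 and give the regioisomeric lactone, and the peracid may oxidise the electron-rich arenes. The fallback fixes the regiochemistry by the direction of enolisation instead of by migratory aptitude. It sets out from 19:
- Soft enolisation towards the benzylic C4 (TMSOTf, Et3N, CH2Cl2, 0 °C) gives the silyl enol ether F6.
- Ozonolysis (O3, CH2Cl2/MeOH, −78 °C, dye indicator) cleaves C2=C4 to the keto acid F7.
- F7 is reduced in the same flask (NaBH4) to the hydroxy acid F8.
- Pyridinium p-toluenesulfonate in CH2Cl2 closes the lactone through the benzylic cation under thermodynamic control, which places the aryl group exo and comes back to the route at 20.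

## Further compounds

F1 | step 8 | 2-[(1Z,3S)-3-{3-methoxy-4-[(triisopropylsilyl)oxy]phenyl}-3-({(2E)-3-{3,5-dimethoxy-4-[(triisopropylsilyl)oxy]phenyl}prop-2-en-1-yl}oxy)prop-1-en-1-yl]-4,4,5,5-tetramethyl-1,3,2-dioxaborolane | COc1cc([C@H](/C=C\B2OC(C)(C)C(C)(C)O2)OC/C=C/c2cc(OC)c(O[Si](C(C)C)(C(C)C)C(C)C)c(OC)c2)ccc1O[Si](C(C)C)(C(C)C)C(C)C
F2 | step 2 | rac-1-{3-methoxy-4-[(triisopropylsilyl)oxy]phenyl}prop-2-yn-1-ol | COc1cc(C(O)C#C)ccc1O[Si](C(C)C)(C(C)C)C(C)C
F3 | step 2 | (1R)-1-{3-methoxy-4-[(triisopropylsilyl)oxy]phenyl}prop-2-yn-1-yl acetate | COc1cc([C@@H](C#C)OC(C)=O)ccc1O[Si](C(C)C)(C(C)C)C(C)C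
F4 | step 6 | (2E)-3-{3,5-dimethoxy-4-[(triisopropylsilyl)oxy]phenyl}prop-2-en-1-yl acetate | COc1cc(/C=C/COC(C)=O)cc(OC)c1O[Si](C(C)C)(C(C)C)C(C)C
F5 | step 6 | (1R)-1-{3-methoxy-4-[(triisopropylsilyl)oxy]phenyl}-3-(trimethylsilyl)prop-2-yn-1-yl (2E)-3-{3,5-dimethoxy-4-[(triisopropylsilyl)oxy]phenyl}prop-2-en-1-yl ether | COc1cc([C@H](C#C[Si](C)(C)C)OC/C=C/c2cc(OC)c(O[Si](C(C)C)(C(C)C)C(C)C)c(OC)c2)ccc1O[Si](C(C)C)(C(C)C)C(C)C
F6 | step 11 | trimethylsilyl enol ether of 19 towards C4 (4-ArG-7-ArS-6-(trimethylsilyloxy)-3-oxabicyclo[3.2.0]hept-6-ene, C1, C5 and C8 configured as in 19) | COc1cc([C@H]2OC[C@H]3[C@@H]2C(O[Si](C)(C)C)=C3c2cc(OC)c(O[Si](C(C)C)(C(C)C)C(C)C)c(OC)c2)ccc1O[Si](C(C)C)(C(C)C)C(C)C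
F7 | step 11 | keto acid: 2-ArG-4-(ArS-carbonyl)tetrahydrofuran-3-carboxylic acid, C1, C5 and C8 configured as in 19, carboxyl and aroyl groups cis | COc1cc([C@H]2OC[C@H](C(=O)c3cc(OC)c(O[Si](C(C)C)(C(C)C)C(C)C)c(OC)c3)[C@@H]2C(O)=O)ccc1O[Si](C(C)C)(C(C)C)C(C)C
F8 | step 11 | hydroxy acid: 2-ArG-4-[ArS(hydroxy)methyl]tetrahydrofuran-3-carboxylic acid, both C4 epimers, other centres as in F7 | COc1cc([C@H]2OC[C@H](C(O)c3cc(OC)c(O[Si](C(C)C)(C(C)C)C(C)C)c(OC)c3)[C@@H]2C(O)=O)ccc1O[Si](C(C)C)(C(C)C)C(C)C
A1 | alternative 1 | [(2S,3R)-3-(4-benzyloxy-3,5-dimethoxyphenyl)oxiran-2-yl]methanol (cis-oxirane) | OC[C@@H]1O[C@@H]1c1cc(OC)c(OCc2ccccc2)c(OC)c1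
A2 | alternative 1 | dimethyl 2-(4-benzyloxy-3-methoxybenzylidene)malonate | COC(=O)C(=Cc1ccc(OCc2ccccc2)c(OC)c1)C(=O)OC
A3 | alternative 1 | methyl (1S,4S,5R,8R)-8-(4-benzyloxy-3-methoxyphenyl)-4-(4-benzyloxy-3,5-dimethoxyphenyl)-2-oxo-3,7-dioxabicyclo[3.3.0]octane-1-carboxylate | COc1cc([C@H]2OC[C@H]3[C@]2(C(=O)OC)C(=O)O[C@@H]3c2cc(OC)c(OCc4ccccc4)c(OC)c2)ccc1OCc1ccccc1
A4 | alternative 2 | methyl (1R,4S,5S)-4-[4-(tert-butyldimethylsilyloxy)-3,5-dimethoxyphenyl]-2-oxo-3-oxabicyclo[3.1.0]hexane-1-carboxylate (aryl trans to the cyclopropane CH2) | COC(=O)[C@@]12C[C@@H]1[C@@H](c1cc(OC)c(O[Si](C)(C)C(C)(C)C)c(OC)c1)OC2=O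
A5 | alternative 2 | 4-(tert-butyldimethylsilyloxy)-3-methoxybenzaldehyde | COc1cc(C=O)ccc1O[Si](C)(C)C(C)(C)C
A6 | alternative 2 | methyl (1S,4S,5R,8R)-8-[4-(tert-butyldimethylsilyloxy)-3-methoxyphenyl]-4-[4-(tert-butyldimethylsilyloxy)-3,5-dimethoxyphenyl]-2-oxo-3,7-dioxabicyclo[3.3.0]octane-1-carboxylate | COc1cc([C@H]2OC[C@H]3[C@]2(C(=O)OC)C(=O)O[C@@H]3c2cc(OC)c(O[Si](C)(C)C(C)(C)C)c(OC)c2)ccc1O[Si](C)(C)C(C)(C)C
A7 | alternative 3 | (5S)-5-(4-benzyloxy-3,5-dimethoxyphenyl)furan-2(5H)-one | O=C1C=C[C@@H](c2cc(OC)c(OCc3ccccc3)c(OC)c2)O1
A8 | alternative 3 | {[(4-benzyloxy-3-methoxyphenyl)(chloro)methoxy]methyl}trimethylsilane | COc1cc(C(Cl)OC[Si](C)(C)C)ccc1OCc1ccccc1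
A9 | alternative 3 | carbonyl ylide from A8 ((4-benzyloxy-3-methoxybenzylidene)oxonium methylide) | COc1cc(C=[O+][CH2-])ccc1OCc1ccccc1
A10 | alternative 3 | (1S,4S,5R,8S)-8-(4-benzyloxy-3-methoxyphenyl)-4-(4-benzyloxy-3,5-dimethoxyphenyl)-3,7-dioxabicyclo[3.3.0]octan-2-one | COc1cc([C@H]2OC[C@H]3[C@@H]2C(=O)O[C@@H]3c2cc(OC)c(OCc4ccccc4)c(OC)c2)ccc1OCc1ccccc1
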